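Write the balance on the electrophile, with X the fraction of its charge reacted.

electrophile 0.050 M; solid base 0.100 M; time 4.0 h

- the concentration of nucleophile at which the part of the electrophile that has reacted at 4.0 h is just 80%, in M

    electrophile + nucleophile → acid set free + product (k1 = 0.258 M⁻¹ min⁻¹)
    nucleophile + acid set free ⇌ protonated nucleophile, settled at all times (K2 = 59000 M⁻¹)
    acid set free + free base ⇌ salt of the base (K3 = 54900 M⁻¹, k3 = 1.78 M⁻¹ min⁻¹)
    solid base ⇌ free base, rate k4*(cs4 - [free base]) while solid is left; crystals form when [free base] > cs4 (cs4 = 18 mM, k4 = 0.00838 min⁻¹)

This flask holds solid base at 0.100 M, twice the electrophile, enough on paper for the acid set free; yet I price each electrophile at two nucleophiles, one coupled and one protonated. I call 0.100 M of nucleophile the full price of the electrophile charge, and f the nucleophile charge as a fraction of it. With θ, the coupling constant times electrophile charge times time, at 3.10: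

dX/dt ∝ θ(1 − X)(f − X)

X = f(1 − E)/(1 − fE), where E = exp(−2θ(1 − f))

I try f halfway between 80% and the whole charge, 90.0%, which is 0.0900 M. Then E is 0.538 and X is 80.6%, more than wanted, so I commit to a charge a little under that. Below full price, the nucleophile is the limiting reagent.

The price holds because, at X = 80% in this flask at the trial charge, with 59000 M⁻¹ holding the free acid down and the free base taken at its solubility 18 mM, handover to the base moves X at 0.00261 h⁻¹ against 0.0310 h⁻¹ for coupling.

The forecast gives 0.0885 M, since “each electrophile effectively uses up two nucleophiles”. The flask gives 0.0889 M.

In this flask half of the coupling turnover up to 4.0 h is done by 0.506 h, ahead of half of the dissolving of solid base at 1.14 h, and passing acid to the free base makes no difference. In this flask at 0.400 h, with 34.7% of the electrophile used, the full price leaves 61.0% of the nucleophile free, and the flask shows 60.9%; at 12.0 h the electrophile used stands at 88.7%, and the charge over the full price is 88.9%.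

Its constants are those of an exercise; the rest is arithmetic.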